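The vessel is closed and stirred. It holds substrate and a trace of free enzyme, and substrate turns into target.

the same everywhere: substrate 5.0 × 10⁻⁴ M

| charge | free enzyme | temperature | remark | time |
|---|---|---|---|---|
| ash | 0.014 mol% | 18 °C | run made earlier |  |
| elm | 0.056 mol% | 45 °C | run made earlier |  |
| Monday's | 0.028 mol% | 55 °C |  | 8.0 min |
| Thursday's | 0.028 mol% |  | at 5 °C until 6.0 min, from then on at 55 °C | 8.0 min |
| Sunday's | 0.028 mol% | 30 °C |  | 8.0 min |
| Saturday's | 0.028 mol% | 5 °C |  | 8.0 min |

| run | time / min | target / % | substrate / % |
|---|---|---|---|
| ash | 12.0 | 89 | 0 |
| ash | 25.0 | 82 | 1 |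
| ash | 40.0 | 80 | 1 |
| ash | 50.0 | 80 | 1 |
| elm | 1.50 | 31 | 57 |
| elm | 5.00 | 26 | 55 |
| elm | 8.00 | 26 | 56 |
| elm | 12.0 | 23 | 55 |

(standard deviation of a reading: 1.5 percentage points)

- the flask with the highest amount of target, in percent of the substrate charged ("all alike" if they lie within 1.5 percentage points) (Monday's / Thursday's / Sunday's / Saturday's / all alike)
- final target, as a percentage of the substrate charged, in Monday's
- final target, as a percentage of the substrate charged, in Thursday's
- final target, as a percentage of the substrate charged, in Sunday's
- final target, as a percentage of the substrate charged, in Saturday's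

- what was read earlier has a scatter of 1.5 percentage points, one standard deviation

Two chemists dispute Monday's flask, which sits at 55 °C for 8.0 min.

The first chemist asks what the end state must be. She reads the target's share of everything converted from the last readings. That share is 80.8 % in the ash run and 51.1 % in the elm run. In the ash run target also falls from 89 % to 80 % with substrate at 1 %, so target leaks into something unseen. She puts the lower elm share down to heat, though the loading differs too, so she expects a hot flask to end near half of the charge as target. She calls this thermodynamic control.

The second chemist asks how much conversion the enzyme can deliver. In the elm run substrate reads 57 % at 1.50 min and 55 % at 12.0 min, a change of 2 percentage points against a scatter of 1.5 points. So that flask stopped early. Yet the ash run, with a quarter of that loading, reached 1 % of substrate.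

He defines the capacity, the logarithm of c(substrate) at the start over c(substrate) where conversion stops. Read from the last elm reading, it is 0.598. Reckoned as pseudo-first-order in substrate, at one temperature, capacity scales with the loading of free enzyme. Monday's has half the elm loading, which gives 0.299 at 45 °C. Monday's is hotter, so he takes this as a ceiling.

I side with him. That ceiling converts 25.8 % of the substrate, and at the elm share this makes 13.2 % of target, less than her figure.

Thursday's is where she should be right. That flask stands 6.0 min at 5 °C before the heat. If its substrate is converted by then, the heat meets target, and her share applies.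

The forecast takes his side, holding that “the enzyme dies quickly when hot”, and names Saturday's, with 4 % (1 % to 9 %) for Monday's, less than my ceiling, 45 % (28 % to 65 %) for Thursday's, 68 % (55 % to 78 %) for Sunday's and 82 % (62 % to 93 %) for Saturday's.

The flasks give 0.821 % of target in Monday's, 47.5 % in Thursday's, 73.7 % in Sunday's and 98.6 % in Saturday's, the highest of the set. Thursday's holds 98.8 % of target at the change of temperature and ends with 47.5 % of target and 52.3 % of isomer of the product, so in Thursday's near half of the charge stands as target, the region of her view.

    substrate + free enzyme → target + free enzyme, rate k1*[substrate]*[free enzyme]/(1 + ([substrate]/Km1) + ([target]/Kp1)) (0.230 mM, 0.150 mM, k = 7.50 × 10⁵ M⁻¹ s⁻¹, Ea = 11.0 kJ mol⁻¹)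
    target ⇌ isomer of the product (K = 0.490, k = 0.00120 s⁻¹, Ea = 100 kJ mol⁻¹, ΔH = 27.0 kJ mol⁻¹)
    free enzyme → unfolded enzyme (k = 9.30 × 10⁻⁴ s⁻¹, Ea = 263 kJ mol⁻¹)
    (constants at 30 °C)

Monday's keeps 98 % of its substrate, and unfolded enzyme already stands at 100 % after 4.00 min. Its capacity is therefore 0.0175, far below the ceiling. The neighbouring flask is Monday's with 0.007 mol% of free enzyme, a quarter of the loading. Scaling gives a capacity of 0.00436, so 99.6 % of the substrate should remain. That flask keeps 99.6 % of its substrate and ends with 0.207 % of target.

(All runs were computed for substances that don't exist; the scatter is artificial.)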